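**Assumption:** the given SMILES has no stereodescriptors and the molecule has no stereocentres; the hindered biaryl axes are unassigned, so no stereocontrol is needed and the compound is made exactly as drawn, in its free hydrogen sulfate form.

**Retrosynthetic overview**
1. Target 10 ⇐ acidification and eightfold O-debenzylation of sodium sulfate 8 ⇐ O-sulfation of the single free phenol of terphenyl 7.
2. A–B bond: Pinhey ligand coupling of phenol 2 (ring A) with aryllead triacetate 6; the OH that directs the coupling is left as the only free OH, ortho to the new axis, exactly where the sulfate belongs.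
3. Aryllead 6 ⇐ C–H plumbation of symmetric hexabenzyloxybiphenyl 5, whose four aryl C–H are equivalent, so mono-plumbation has no regiochemical ambiguity.
4. B–C bond: the same ligand coupling of 2 with aryllead 3 (from 1), then O-benzylation of the directing OH to give 5.
5. No ring is constructed; three preformed phloroglucinol rings are joined, C–B first, then B–A. Both starting materials (1 and 2) are catalogue compounds.

**Route**

Step 1
Reactants: 1 1,3,5-tris(benzyloxy)benzene; 2 3,5-bis(benzyloxy)phenol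
Product: 4 3,5-bis(benzyloxy)-2-[2,4,6-tris(benzyloxy)phenyl]phenol, via aryllead triacetate 3 (not isolated)
Conditions: Pb(OAc)4 (0.95 equiv), CHCl3, 20 °C, dark; then 2 (1.5 equiv), pyridine (4 equiv), CHCl3, 60 °C
Reagents that add atoms: none
Why: Electrophilic C–H plumbation of the very electron-rich trialkoxyarene gives aryllead triacetate 3, and Pinhey arylation (phenoxide exchange at tetravalent lead, then ligand coupling) delivers the aryl group to the carbon ortho to the OH of 2, a reaction type that tolerates 2,4,6-trialkoxyaryl groups; excess 2 suppresses 2,6-diarylation and no stereocentre is formed.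

Step 2
Reactants: 4 3,5-bis(benzyloxy)-2-[2,4,6-tris(benzyloxy)phenyl]phenol
Product: 5 2,2',4,4',6,6'-hexakis(benzyloxy)-1,1'-biphenyl
Conditions: BnBr (1.5 equiv), K2CO3 (3 equiv), DMF, 60 °C
Reagents that add atoms: benzyl bromide, BrCc1ccccc1
Why: Williamson etherification of the lone phenol caps the directing OH and makes the two rings identical, so all four remaining aryl C–H positions become equivalent.

Step 3
Reactants: 5 2,2',4,4',6,6'-hexakis(benzyloxy)-1,1'-biphenyl; 2 3,5-bis(benzyloxy)phenol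
Product: 7 3,5-bis(benzyloxy)-2-{2,4,6-tris(benzyloxy)-3-[2,4,6-tris(benzyloxy)phenyl]phenyl}phenol, via biaryllead triacetate 6 (not isolated)
Conditions: Pb(OAc)4 (0.7 equiv relative to 5), CHCl3, 20 °C, dark; then 2 (1.5 equiv per Pb), pyridine (4 equiv), CHCl3, 60 °C; unreacted 5 recovered by chromatography
Reagents that add atoms: none
Why: Because 5 is symmetric, mono-plumbation at any of its four equivalent C–H positions gives the single aryllead 6 (substoichiometric Pb(OAc)4 limits double plumbation), and a second Pinhey arylation ortho to the OH of 2 forms the A–B bond and leaves one free OH on ring A next to the axis.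

Step 4
Reactants: 7 3,5-bis(benzyloxy)-2-{2,4,6-tris(benzyloxy)-3-[2,4,6-tris(benzyloxy)phenyl]phenyl}phenol
Product: 8 sodium 3,5-bis(benzyloxy)-2-{2,4,6-tris(benzyloxy)-3-[2,4,6-tris(benzyloxy)phenyl]phenyl}phenyl sulfate
Conditions: SO3·pyridine (6 equiv), pyridine, 55 °C; then aq. NaHCO3; silica gel (CH2Cl2/MeOH)
Reagents that add atoms: sulfur trioxide–pyridine complex, O=S(=O)([O-])[n+]1ccccc1; sodium hydrogencarbonate, [Na+].OC([O-])=O
Why: O-sulfation of a phenol with SO3·pyridine is standard, the substrate has only one free OH so the site is unambiguous, and the NaHCO3 work-up gives the acid-stable sodium salt.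

Step 5
Reactants: 8 sodium 3,5-bis(benzyloxy)-2-{2,4,6-tris(benzyloxy)-3-[2,4,6-tris(benzyloxy)phenyl]phenyl}phenyl sulfate
Product: 10 3,5-dihydroxy-2-[2,4,6-trihydroxy-3-(2,4,6-trihydroxyphenyl)phenyl]phenyl hydrogen sulfate, via sodium sulfate salt 9 (not isolated)
Conditions: H2 (1 atm), 10% Pd/C, THF/MeOH (1:1), 20 °C; filter under Ar; then HCl (1.0 equiv), H2O/MeOH, 0 °C; LH-20 gel filtration (MeOH), lyophilise cold under Ar
Reagents that add atoms: none
Why: Catalytic hydrogenolysis cleaves all eight benzyl ethers while the aryl sulfate monoester, held as its sodium salt, is inert to H2/Pd, and one equivalent of HCl then protonates the sulfate to give the free hydrogen sulfate without excess acid that would hydrolyse it.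

**Compound list**
1 | 1,3,5-tris(benzyloxy)benzene | C(c1ccccc1)Oc1cc(OCc2ccccc2)cc(OCc2ccccc2)c1 | starting material
2 | 3,5-bis(benzyloxy)phenol | Oc1cc(OCc2ccccc2)cc(OCc2ccccc2)c1 | starting material
3 | [2,4,6-tris(benzyloxy)phenyl]lead triacetate | CC(=O)O[Pb](OC(C)=O)(OC(C)=O)c1c(OCc2ccccc2)cc(OCc2ccccc2)cc1OCc1ccccc1 | intermediate
4 | 3,5-bis(benzyloxy)-2-[2,4,6-tris(benzyloxy)phenyl]phenol | Oc1cc(OCc2ccccc2)cc(OCc2ccccc2)c1-c1c(OCc2ccccc2)cc(OCc2ccccc2)cc1OCc1ccccc1 | intermediate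
5 | 2,2',4,4',6,6'-hexakis(benzyloxy)-1,1'-biphenyl | C(c1ccccc1)Oc1cc(OCc2ccccc2)cc(OCc2ccccc2)c1-c1c(OCc2ccccc2)cc(OCc2ccccc2)cc1OCc1ccccc1 | intermediate
6 | [2,2',4,4',6,6'-hexakis(benzyloxy)-1,1'-biphenyl-3-yl]lead triacetate | CC(=O)O[Pb](OC(C)=O)(OC(C)=O)c1c(OCc2ccccc2)cc(OCc2ccccc2)c(-c2c(OCc3ccccc3)cc(OCc3ccccc3)cc2OCc2ccccc2)c1OCc1ccccc1 | intermediate
7 | 3,5-bis(benzyloxy)-2-{2,4,6-tris(benzyloxy)-3-[2,4,6-tris(benzyloxy)phenyl]phenyl}phenol | Oc1cc(OCc2ccccc2)cc(OCc2ccccc2)c1-c1c(OCc2ccccc2)cc(OCc2ccccc2)c(-c2c(OCc3ccccc3)cc(OCc3ccccc3)cc2OCc2ccccc2)c1OCc1ccccc1 | intermediate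
8 | sodium 3,5-bis(benzyloxy)-2-{2,4,6-tris(benzyloxy)-3-[2,4,6-tris(benzyloxy)phenyl]phenyl}phenyl sulfate | [Na+].[O-]S(=O)(=O)Oc1cc(OCc2ccccc2)cc(OCc2ccccc2)c1-c1c(OCc2ccccc2)cc(OCc2ccccc2)c(-c2c(OCc3ccccc3)cc(OCc3ccccc3)cc2OCc2ccccc2)c1OCc1ccccc1 | intermediate
9 | sodium 3,5-dihydroxy-2-[2,4,6-trihydroxy-3-(2,4,6-trihydroxyphenyl)phenyl]phenyl sulfate | [Na+].[O-]S(=O)(=O)Oc1cc(O)cc(O)c1-c1c(O)cc(O)c(-c2c(O)cc(O)cc2O)c1O | intermediate
10 | 3,5-dihydroxy-2-[2,4,6-trihydroxy-3-(2,4,6-trihydroxyphenyl)phenyl]phenyl hydrogen sulfate (CNP0244954.0) | O=S(=O)(O)Oc1cc(O)cc(O)c1-c1c(O)cc(O)c(-c2c(O)cc(O)cc2O)c1O | target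

**Step count and risks**

Total steps: 5. Longest linear sequence: 5 (from 1).

Steps most likely to fail:

Step 3 is the riskiest: mono-plumbation of 5 is statistical, and the second ligand coupling is more hindered than the first. The fallback sets out from 5 (with 2 as the ring A source) and returns at 7, replacing ligand coupling at lead by a palladium cross-coupling with a masked ring A.
- 5 is mono-brominated (NBS, 1.0 equiv, CH2Cl2, −20 °C; all C–H equivalent) to 3-bromo-2,2',4,4',6,6'-hexakis(benzyloxy)-1,1'-biphenyl F2, which, unlike 6, can be purified from 5 and dibromide.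
- Separately, 2 is protected (MOMCl, iPr2NEt, CH2Cl2) as 1,3-bis(benzyloxy)-5-(methoxymethoxy)benzene F3.
- F3 is lithiated at the position between OMOM and OBn (n-BuLi, TMEDA, THF, −20 °C) to [2,4-bis(benzyloxy)-6-(methoxymethoxy)phenyl]lithium F4.
- F4 is quenched with 2-isopropoxy-4,4,5,5-tetramethyl-1,3,2-dioxaborolane to give 2-[2,4-bis(benzyloxy)-6-(methoxymethoxy)phenyl]-4,4,5,5-tetramethyl-1,3,2-dioxaborolane F5.
- Suzuki–Miyaura coupling of F2 with F5 (Pd(OAc)2, SPhos, K3PO4, toluene/H2O, 100 °C) gives 1,5-bis(benzyloxy)-3-(methoxymethoxy)-2-{2,4,6-tris(benzyloxy)-3-[2,4,6-tris(benzyloxy)phenyl]phenyl}benzene F6.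
- HCl in MeOH/THF at 45 °C removes the MOM group to give 7.

Step 1 may fail through incomplete plumbation of 1, over-arylation of 2, or poor ortho selectivity in the first ligand coupling. The fallback sets out from 1 and returns at 5, bypassing 4 and step 2 by a reductive homocoupling.
- 1 is mono-iodinated (NIS, MeCN, 0 °C) to 1,3,5-tris(benzyloxy)-2-iodobenzene F1.
- Ullmann coupling of F1 (activated Cu powder, DMF, 140 °C) gives 5; protodeiodinated 1 is recycled.

Step 5 may fail because the eightfold hydrogenolysis is run on an ionic aryl sulfate, and the product is air- and acid-sensitive. The fallback sets out from 7 and returns at 9, carrying the sulfate as a neutral, chromatographable diester that is unmasked last.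
- 7 is treated with neopentyl chlorosulfate (NaHMDS, THF, −78 to 0 °C) to give 3,5-bis(benzyloxy)-2-{2,4,6-tris(benzyloxy)-3-[2,4,6-tris(benzyloxy)phenyl]phenyl}phenyl neopentyl sulfate F7.
- Hydrogenolysis (H2, Pd/C, EtOAc/MeOH) gives 3,5-dihydroxy-2-[2,4,6-trihydroxy-3-(2,4,6-trihydroxyphenyl)phenyl]phenyl neopentyl sulfate F8.
- Dealkylation at the neopentyl carbon with NaN3 (DMF, 70 °C, Ar) gives 9, which is acidified as in step 5 to 10.

**Further compounds**
F1 | step 1 | 1,3,5-tris(benzyloxy)-2-iodobenzene | Ic1c(OCc2ccccc2)cc(OCc2ccccc2)cc1OCc1ccccc1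
F2 | step 3 | 3-bromo-2,2',4,4',6,6'-hexakis(benzyloxy)-1,1'-biphenyl | Brc1c(OCc2ccccc2)cc(OCc2ccccc2)c(-c2c(OCc3ccccc3)cc(OCc3ccccc3)cc2OCc2ccccc2)c1OCc1ccccc1
F3 | step 3 | 1,3-bis(benzyloxy)-5-(methoxymethoxy)benzene | COCOc1cc(OCc2ccccc2)cc(OCc2ccccc2)c1
F4 | step 3 | [2,4-bis(benzyloxy)-6-(methoxymethoxy)phenyl]lithium | [Li]c1c(OCOC)cc(OCc2ccccc2)cc1OCc1ccccc1
F5 | step 3 | 2-[2,4-bis(benzyloxy)-6-(methoxymethoxy)phenyl]-4,4,5,5-tetramethyl-1,3,2-dioxaborolane | COCOc1cc(OCc2ccccc2)cc(OCc2ccccc2)c1B1OC(C)(C)C(C)(C)O1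
F6 | step 3 | 1,5-bis(benzyloxy)-3-(methoxymethoxy)-2-{2,4,6-tris(benzyloxy)-3-[2,4,6-tris(benzyloxy)phenyl]phenyl}benzene | COCOc1cc(OCc2ccccc2)cc(OCc2ccccc2)c1-c1c(OCc2ccccc2)cc(OCc2ccccc2)c(-c2c(OCc3ccccc3)cc(OCc3ccccc3)cc2OCc2ccccc2)c1OCc1ccccc1
F7 | step 5 | 3,5-bis(benzyloxy)-2-{2,4,6-tris(benzyloxy)-3-[2,4,6-tris(benzyloxy)phenyl]phenyl}phenyl neopentyl sulfate | CC(C)(C)COS(=O)(=O)Oc1cc(OCc2ccccc2)cc(OCc2ccccc2)c1-c1c(OCc2ccccc2)cc(OCc2ccccc2)c(-c2c(OCc3ccccc3)cc(OCc3ccccc3)cc2OCc2ccccc2)c1OCc1ccccc1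
F8 | step 5 | 3,5-dihydroxy-2-[2,4,6-trihydroxy-3-(2,4,6-trihydroxyphenyl)phenyl]phenyl neopentyl sulfate | CC(C)(C)COS(=O)(=O)Oc1cc(O)cc(O)c1-c1c(O)cc(O)c(-c2c(O)cc(O)cc2O)c1O
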